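Ring numbering used throughout: C1 (OMe), C2 (OH), C3 (Br), C4 (Br), C5 (CH2OH), C6 (Br).

## The problem

The target, (2,3,6-tribromo-4-hydroxy-5-methoxyphenyl)methanol, is a single benzene ring with all six positions substituted. There is no ring fusion and no chain to assemble, so the task is to place six substituents without positional ambiguity. The molecule has no stereocentre, so nothing has to be set or relayed. The two vicinal oxygens must be told apart: the C1 oxygen carries methyl and the C2 oxygen carries hydrogen. The three bromines sit at C3, C4 and C6, a pattern that electrophilic substitution on a simple catechol ether does not deliver cleanly. The aryl C–Br bonds will not survive hydrogenolysis, halogen–metal exchange reagents or aggressive hydride donors. The para-hydroxybenzyl alcohol ionises easily at the benzylic carbon in acid or hot base, so it should be unveiled last and worked up near neutral pH. The enabling feature is that the C1 oxygen is flanked by the oxygen-bearing C2 and the bromine-bearing C6, while the C5 carbon substituent is para to the C2 oxygen. That is the arrangement left when a 3-alkoxy-4-bromofuran adds across a 3-bromopropiolate and the oxygen bridge opens: the furan oxygen becomes the C1 oxygen, the alkoxy group the C2 oxygen, the furan bromine the C3 bromine, and the alkyne carbons become C6–Br and the C5 ester.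

## Retrosynthesis

**11 from 10.** The hydroxymethyl group at C5 is traced back to a methyl ester, so target 11 comes from methyl 2,3,6-tribromo-4-hydroxy-5-methoxybenzoate 10. The ester is the form in which the alkyne delivers this carbon. Keeping it until the end means the ionisable benzylic alcohol never meets bromine, base or Lewis acid. The forward step must reduce a doubly ortho-brominated ester beside a free phenol without touching any C–Br bond.

**10 from 9.** The C2 hydroxyl is uncovered from a benzyl ether, giving methyl 4-(benzyloxy)-2,3,6-tribromo-5-methoxybenzoate 9. A methyl group here would erase the difference between the two oxygens. Benzyl survives copper coupling, heat, bromine and carbonate, and it can be removed without hydrogen gas. The forward step must cleave O–benzyl next to O–methyl and leave the bromines alone.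

**9 from 8.** The O–CH3 bond at C1 is cut to give phenol 8, methyl 4-(benzyloxy)-2,3,6-tribromo-5-hydroxybenzoate. Compound 8 has a single free hydroxyl, so the alkylation has no selectivity question. This is where the built-in differentiation of the oxygens pays off.

**8 from 7.** The C4–Br bond is cut to give methyl 4-(benzyloxy)-2,5-dibromo-3-hydroxybenzoate 7. C4 derives from a furan α-carbon that must carry hydrogen through the cycloaddition, so this bromine is added afterwards. In 7 the C4–H is the only ring hydrogen and is para to the free C1 phenol, whose two ortho positions are blocked. The forward bromination must work on a ring deactivated by two bromines and an ester.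

**7 from 3 and 5 via 6.** The ring bonds C1–C6 and C4–C5 are cut and the C4–O bond is re-formed, leading through oxanorbornadiene 6 to 3-(benzyloxy)-4-bromofuran 3 and methyl 3-bromopropiolate 5. Other (4+2) dissections of the ring need a fully substituted acyclic or heterocyclic diene. This one uses an aromatic furan whose own oxygen becomes the C1 oxygen, and the electron-rich diene is matched with an electron-poor alkyne. A pentasubstituted benzene is reduced to two small fragments. The forward reaction must be regioselective twice: in the cycloaddition, and in the direction in which the bridge opens.

**3 from 1 and 2.** The furan C3–O bond is cut to give 3,4-dibromofuran 1 and benzyl alcohol 2. The symmetry of 1 removes any site question, leaving only the need to stop after one substitution.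

**5 from 4.** The alkyne C–Br bond is cut to give methyl propiolate 4. The forward step is a terminal-alkyne bromination.

## Roads not taken

**Alternative 1: aryne dibromination.**
- **Cut:** the C3–Br and C4–Br bonds.
- **Forward key step:** fluoride unmasks aryne A3 from silyl triflate A2, and bromine adds across the strained bond to give the bis(methoxymethyl) ether A1 of the target.
- **Merits:** the two adjacent bromines are placed by the position of the aryne alone. No directing effect is involved and the conditions are nearly neutral. In positional certainty for C3 and C4 this road is better than any electrophilic substitution.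
- **Weak points:** A2 is itself a hexasubstituted benzene. It already needs the C6 bromine, both oxygens, the C5 carbon, a silyl group and an extra phenolic oxygen that is later discarded as triflate. Installing silicon ortho to a triflate normally uses aryl-metal chemistry that endangers the C6 bromine. Fluoride and elemental bromine in one flask invite aryl fluoride and monobromide by-products. Acidic removal of two acetal groups at the end exposes the benzylic position to solvolysis.
- **Comparison:** the chosen plan brings C3–Br and C6–Br in on the building blocks and has a single open position for the third, so little positional risk remains, and it is much shorter.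

**Alternative 2: thiophene dioxide cycloaddition.**
- **Cut:** the C3–C4 and C5–C6 bonds.
- **Forward key step:** 2,5-dibromo-3,4-dimethoxythiophene 1,1-dioxide A4 adds to the same bromoalkyne 5, and loss of SO2 gives methyl 2,3,6-tribromo-4,5-dimethoxybenzoate A5.
- **Merits:** the complete hexasubstituted ring with all three bromines appears in one step. The diene is symmetric, so there is no regiochemical question. On paper this is the shortest ring construction and needs no late bromination; in both respects it is better than the chosen plan.
- **Weak points:** the two oxygens arrive as identical methyl ethers. The C2 methoxy would have to be cleaved selectively beside the C1 methoxy when both are flanked by bromine, and there is no strong structural reason for that selectivity. The sulfone diene is electron-poor and so is the alkyne, so the pairing is electronically mismatched and would need temperatures at which the diene can dimerise. Oxidising an electron-rich dialkoxythiophene to its dioxide is also not routine.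
- **Comparison:** the chosen plan offers a matched diene–dienophile pair and two oxygens that are already different when the ring forms.

**Alternative 3: halogen dance and formylation.**
- **Cut:** the C6–Br bond and the bond from C5 to its carbon substituent.
- **Forward key step:** LiN(iPr)2 removes the only ring hydrogen of the protected tribromide A6 at C6. Bromine then moves from C5 to C6, and the lithium now at C5 is formylated to give aldehyde A7.
- **Merits:** this is the shortest road overall, from a cheap methoxyphenol-derived arene, with the oxygens already differentiated. In step count and material cost it beats the chosen plan.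
- **Weak points:** the outcome rests on an equilibrium between aryl anions. The first anion, between a methoxy group and a bromine, is already well stabilised, so migration to the position between two bromines need not be complete. Incomplete migration gives the wrong aldehyde isomer. Intermolecular bromine transfer gives di- and tetrabromo arenes. An aryllithium ortho to bromine can lose LiBr to an aryne. The final acidic deprotection again threatens the benzylic position.
- **Comparison:** in the chosen plan every substituent position is fixed by bond construction and not by an anion equilibrium.

Key step: step 3

Remark on the chemistry: the only stereogenic atoms on the route are the two bridgeheads of 6. They form as a racemate and are erased on aromatisation; the SMILES of 6 shows one enantiomer.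

## Route

Step 1
Reactants: 1 3,4-dibromofuran; 2 benzyl alcohol
Product: 3 3-(benzyloxy)-4-bromofuran
Conditions: 1 (2.5 equiv), CuI (10 mol %), 3,4,7,8-tetramethyl-1,10-phenanthroline (20 mol %), Cs2CO3 (1.5 equiv), PhMe, 100 °C, sealed tube
Reagents that add atoms: none
Why: Ullmann-type copper-catalysed C–O coupling of a heteroaryl bromide with a primary alcohol; the first alkoxy group makes the ring more electron-rich and the second C–Br bond slower to react, and the excess of symmetric 1 (recovered by distillation) further favours mono-substitution.

Step 2
Reactants: 4 methyl propiolate
Product: 5 methyl 3-bromopropiolate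
Conditions: NBS (1.15 equiv), AgNO3 (10 mol %), acetone, rt, dark
Reagents that add atoms: N-bromosuccinimide, O=C1CCC(=O)N1Br
Why: Silver-catalysed electrophilic bromination of a terminal alkyne through the silver acetylide, a standard preparation of 1-bromoalkynes that leaves the ester untouched.

Step 3
Reactants: 3 3-(benzyloxy)-4-bromofuran; 5 methyl 3-bromopropiolate
Product: 7 methyl 4-(benzyloxy)-2,5-dibromo-3-hydroxybenzoate, via oxanorbornadiene cycloadduct 6 (not isolated)
Conditions: 5 (1.5 equiv), PhMe, 75 °C, dark; then BF3·OEt2 (0.2 equiv), CH2Cl2, −20 to 0 °C
Reagents that add atoms: none
Why: Thermal intermolecular (4+2) cycloaddition of the electron-rich furan 3 (termini furan C2 and C5) with the electron-poor bromoalkynoate 5 closes the six-membered carbocycle by forming the C1–C6 and C4–C5 bonds and gives oxanorbornadiene 6. The regioselectivity comes from polarity: furan C2 is the β-carbon of the benzyl enol ether and the most nucleophilic diene terminus, the bromine-bearing β-carbon of 5 is the conjugate-acceptor terminus, so these two join and the ester ends para to the benzyloxy group. BF3·OEt2 then coordinates the bridge oxygen and the C–O bond breaks at C4, because only that cation is conjugated through the C3=C2 enol ether to the benzyloxy oxygen; loss of the C1 proton aromatises the ring and leaves the bridge oxygen as the C1 phenol. The closest known reaction type is the furan–alkyne Diels–Alder reaction followed by acid-mediated isomerisation of the 7-oxanorbornadiene to a phenol, known for furans with bromopropiolate esters and for 3-alkoxyfurans with acetylenic esters. The two bridgehead stereocentres of 6 form as a racemate with the hydrogens necessarily cis and vanish on aromatisation, so no stereocontrol is needed. An anhydrous Lewis acid at low temperature avoids water capture of the oxocarbenium ion, which would cost the benzyl group.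

Step 4
Reactants: 7 methyl 4-(benzyloxy)-2,5-dibromo-3-hydroxybenzoate
Product: 8 methyl 4-(benzyloxy)-2,3,6-tribromo-5-hydroxybenzoate
Conditions: Br2 (1.1 equiv), NaOAc (1.5 equiv), AcOH, rt, dark
Reagents that add atoms: bromine, BrBr
Why: Electrophilic aromatic bromination directed by the free C1 phenol to its para position C4, the only ring C–H, since both ortho positions are occupied; acetate buffers the HBr so the benzyl ether is not cleaved.

Step 5
Reactants: 8 methyl 4-(benzyloxy)-2,3,6-tribromo-5-hydroxybenzoate
Product: 9 methyl 4-(benzyloxy)-2,3,6-tribromo-5-methoxybenzoate
Conditions: MeI (3 equiv), K2CO3 (2 equiv), DMF, rt to 40 °C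
Reagents that add atoms: iodomethane, CI
Why: Williamson O-methylation of the only free hydroxyl; the acidic, bromine-flanked phenol is fully deprotonated by carbonate, and the small electrophile copes with the two ortho substituents.

Step 6
Reactants: 9 methyl 4-(benzyloxy)-2,3,6-tribromo-5-methoxybenzoate
Product: 10 methyl 2,3,6-tribromo-4-hydroxy-5-methoxybenzoate
Conditions: BCl3 (2 equiv), pentamethylbenzene (3 equiv), CH2Cl2, −78 °C; then H2O
Reagents that add atoms: none
Why: Lewis-acid debenzylation with a non-basic cation scavenger; at −78 °C the benzyl group ionises and is trapped by pentamethylbenzene, while the methyl ether, the methyl ester and the aryl bromides (which would not survive hydrogenolysis) remain.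

Step 7
Reactants: 10 methyl 2,3,6-tribromo-4-hydroxy-5-methoxybenzoate
Product: 11 (2,3,6-tribromo-4-hydroxy-5-methoxyphenyl)methanol
Conditions: (iBu)2AlH (4 equiv), CH2Cl2/THF, −78 to 0 °C; then aq. potassium sodium tartrate (KNaC4H4O6), pH about 7
Reagents that add atoms: none
Why: Ester reduction with diisobutylaluminium hydride; the first equivalent converts the phenol to its aluminium phenoxide, further equivalents take the ester through the aldehyde to the alkoxide, the aryl bromides are inert to this electrophilic hydride at or below 0 °C, and the near-neutral tartrate work-up avoids benzylic ionisation of the product.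

## Compound list

1 | 3,4-dibromofuran | Brc1cocc1Br | starting material
2 | benzyl alcohol | OCc1ccccc1 | starting material
3 | 3-(benzyloxy)-4-bromofuran | Brc1cocc1OCc1ccccc1 | intermediate
4 | methyl propiolate | COC(=O)C#C | starting material
5 | methyl 3-bromopropiolate | COC(=O)C#CBr | intermediate
6 | racemic methyl (1R*,4R*)-5-(benzyloxy)-3,6-dibromo-7-oxabicyclo[2.2.1]hepta-2,5-diene-2-carboxylate (not isolated; (1R,4R) enantiomer drawn) | COC(=O)C1=C(Br)[C@@H]2O[C@H]1C(Br)=C2OCc1ccccc1 | intermediate
7 | methyl 4-(benzyloxy)-2,5-dibromo-3-hydroxybenzoate | COC(=O)c1cc(Br)c(OCc2ccccc2)c(O)c1Br | intermediate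
8 | methyl 4-(benzyloxy)-2,3,6-tribromo-5-hydroxybenzoate | COC(=O)c1c(Br)c(Br)c(OCc2ccccc2)c(O)c1Br | intermediate
9 | methyl 4-(benzyloxy)-2,3,6-tribromo-5-methoxybenzoate | COC(=O)c1c(Br)c(Br)c(OCc2ccccc2)c(OC)c1Br | intermediate
10 | methyl 2,3,6-tribromo-4-hydroxy-5-methoxybenzoate | COC(=O)c1c(Br)c(Br)c(O)c(OC)c1Br | intermediate
11 | (2,3,6-tribromo-4-hydroxy-5-methoxyphenyl)methanol | COc1c(O)c(Br)c(Br)c(CO)c1Br | target

## Step count and risks

Total step count: 7. Longest linear sequence: 6 steps (steps 1, 3, 4, 5, 6, 7); step 2 is a one-step branch.

**Step 3 (key step).** The most likely failures are:
- conjugate addition–elimination of the nucleophilic furan C2 onto the bromoalkynoate instead of ring closure;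
- a cycloaddition slowed by the furan bromine and the disubstituted alkyne, so that the alkoxyfuran decomposes thermally first;
- erosion of regioselectivity, or loss of the benzyl group during the opening.

The fallback moves the C6 bromine from the alkyne to a later electrophilic substitution. It sets out from 3 and 4, skipping step 2. The smaller and more reactive methyl propiolate 4 adds to 3 in PhMe at 60 °C with the same polarity control. This gives racemic methyl (1R*,4S*)-5-(benzyloxy)-6-bromo-7-oxabicyclo[2.2.1]hepta-2,5-diene-2-carboxylate F1, which is opened in the same flask with catalytic BF3·OEt2 to methyl 4-(benzyloxy)-3-bromo-5-hydroxybenzoate F2. The two remaining ring hydrogens of F2 are ortho and para to the free phenol. Both are brominated in one operation with Br2 (2.2 equiv), NaOAc and AcOH, and the route is rejoined at 8.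

**Step 1.** The coupling may run on to the bis-ether, reduce a C–Br bond, or stall because oxidative addition into the electron-rich heteroaryl bromide is slow; the product may also decompose at 100 °C. The fallback reverses the polarity of the furan carbon and sets out from 1. One bromine–lithium exchange with n-BuLi (1.0 equiv) in Et2O at −78 °C gives (4-bromofuran-3-yl)lithium F3. Trapping with B(OiPr)3 and treatment with aqueous KHF2 gives potassium (4-bromofuran-3-yl)trifluoroborate F4. Oxidative copper etherification of F4 with benzyl alcohol 2 (Cu(OAc)2·H2O 10 mol %, 4-(dimethylamino)pyridine, 4 Å molecular sieves, O2, CH2Cl2, rt) returns to the route at 3. Mono-substitution is then fixed by the stoichiometry of the exchange.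

**Step 4.** Substitution at a C–H flanked by bromine and an ester may be slow enough that oxidation of the catechol mono-ether, or acid cleavage of the benzyl ether by HBr, takes over. The fallback replaces electrophilic substitution with deprotonative metalation and sets out from 7. Methylation first (MeI, K2CO3, DMF) gives methyl 4-(benzyloxy)-2,5-dibromo-3-methoxybenzoate F5. Its only ring hydrogen, acidified by the ortho ester and ortho bromine, is removed with TMPMgCl·LiCl in THF at −40 °C. This gives [3-(benzyloxy)-2,5-dibromo-4-methoxy-6-(methoxycarbonyl)phenyl]magnesium chloride F6. Quenching with 1,2-dibromo-1,1,2,2-tetrachloroethane returns to the route at 9, bypassing 8.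

**Step 7.** The aluminium phenoxide formed first donates into the para ester, and the two ortho bromines hinder hydride delivery. The reduction may therefore stall at the aldehyde stage, and forcing it risks loss of bromine. Benzylic ionisation of the product on work-up is a second hazard. The fallback masks the phenol and sets out from 10. Silylation (tert-butyldimethylsilyl chloride, imidazole, DMF) gives methyl 2,3,6-tribromo-4-[(tert-butyldimethylsilyl)oxy]-5-methoxybenzoate F7. Reduction with (iBu)2AlH in CH2Cl2 at −78 °C gives {2,3,6-tribromo-4-[(tert-butyldimethylsilyl)oxy]-5-methoxyphenyl}methanol F8. Desilylation with Bu4NF buffered with AcOH in THF at 0 °C returns to the route at 11.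

## Further compounds

F1 | step 3 | racemic methyl (1R*,4S*)-5-(benzyloxy)-6-bromo-7-oxabicyclo[2.2.1]hepta-2,5-diene-2-carboxylate | COC(=O)C1=C[C@@H]2O[C@H]1C(Br)=C2OCc1ccccc1
F2 | step 3 | methyl 4-(benzyloxy)-3-bromo-5-hydroxybenzoate | COC(=O)c1cc(O)c(OCc2ccccc2)c(Br)c1
F3 | step 1 | (4-bromofuran-3-yl)lithium | [Li]c1cocc1Br
F4 | step 1 | potassium (4-bromofuran-3-yl)trifluoroborate | [K+].F[B-](F)(F)c1cocc1Br
F5 | step 4 | methyl 4-(benzyloxy)-2,5-dibromo-3-methoxybenzoate | COC(=O)c1cc(Br)c(OCc2ccccc2)c(OC)c1Br
F6 | step 4 | [3-(benzyloxy)-2,5-dibromo-4-methoxy-6-(methoxycarbonyl)phenyl]magnesium chloride | COC(=O)c1c([Mg]Cl)c(Br)c(OCc2ccccc2)c(OC)c1Br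
F7 | step 7 | methyl 2,3,6-tribromo-4-[(tert-butyldimethylsilyl)oxy]-5-methoxybenzoate | COC(=O)c1c(Br)c(Br)c(O[Si](C)(C)C(C)(C)C)c(OC)c1Br
F8 | step 7 | {2,3,6-tribromo-4-[(tert-butyldimethylsilyl)oxy]-5-methoxyphenyl}methanol | OCc1c(Br)c(Br)c(O[Si](C)(C)C(C)(C)C)c(OC)c1Br
A1 | alternative 1 | 1,2,4-tribromo-5-methoxy-6-(methoxymethoxy)-3-[(methoxymethoxy)methyl]benzene | COCOc1c(OC)c(Br)c(COCOC)c(Br)c1Br
A2 | alternative 1 | 5-bromo-4-methoxy-3-(methoxymethoxy)-6-[(methoxymethoxy)methyl]-2-(trimethylsilyl)phenyl trifluoromethanesulfonate | COCOc1c(OC)c(Br)c(COCOC)c(OS(=O)(=O)C(F)(F)F)c1[Si](C)(C)C
A3 | alternative 1 | 5-bromo-4-methoxy-3-(methoxymethoxy)-6-[(methoxymethoxy)methyl]-1,2-didehydrobenzene | COCOC1=C(OC)C(Br)=C(COCOC)C#C1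
A4 | alternative 2 | 2,5-dibromo-3,4-dimethoxythiophene 1,1-dioxide | COC1=C(Br)S(=O)(=O)C(Br)=C1OC
A5 | alternative 2 | methyl 2,3,6-tribromo-4,5-dimethoxybenzoate | COC(=O)c1c(Br)c(Br)c(OC)c(OC)c1Br
A6 | alternative 3 | 1,2,3-tribromo-5-methoxy-4-(methoxymethoxy)benzene | COCOc1c(OC)cc(Br)c(Br)c1Br
A7 | alternative 3 | 2,3,6-tribromo-5-methoxy-4-(methoxymethoxy)benzaldehyde | COCOc1c(OC)c(Br)c(C=O)c(Br)c1Br
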